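**Remark (numbering):** atom labels follow the usage for this alkaloid family: pyrrole N4, C3, C2, C1, C9a; azepane C5–C9; cyclohexane C9, C10 (ethyl), C11 (O), C12; lactone A = O–C11, C12, C13 (methyl), C14 (C=O); lactone B = C18 (O), C19, C20 (methyl), C21 (C=O). With these labels the target is 9R,10R,11S,12R,13R,18S,20S.

## The problem

The skeleton is a pyrrole (N4, C3, C2, C1, C9a) that shares its N4–C9a edge with an azepane (C5 to C9) and its C1–C9a edge with a cyclohexane (C9 to C12); the cyclohexane carries a cis-fused α-methyl-γ-butyrolactone (lactone A) and pyrrole C3 carries a second one (lactone B). The seven stereocentres form two groups that cannot influence each other across the flat pyrrole: C9, C10, C11, C12, C13 on one side and C18, C20 on the other, so the second group needs the chiral pool or a reagent. In the first group the substituents at C9/C10 and at C10/C11 are trans and the hydrogens at C11, C12 and C13 are all cis. C10 can therefore control C9 (trans alkylation), C11 (the equatorial, equilibrated position next to a carbonyl) and, through C11, both C12 and C13 if these are made together by delivery of H2 to one face of a C12=C13 butenolide. The C13 methyl lies on the concave face, cis to C1, which is not the outcome of enolate methylation and should not meet base once set. The trialkylpyrrole is sensitive to oxidants and strong acid, and the C18–O bond is a pyrrol-2-ylcarbinyl ester that ionises (azafulvenium ion) and hydrogenolyses easily, so lactone B must come late. The feature that opens the plan is the pyrrole itself: C9a (bonded to N4, C1, C9) stands at the oxidation level of the carbonyl of a seven-membered lactam, N4–C3 is the N–CH2 of glycine, and C1=C2 is an alkyne whose chain C12–C11–C10 runs back to the lactam α-carbon C9. The pyrrole and the cyclohexane ring can therefore be made in one cycloaddition of a caprolactam-derived mesoionic dipole, with CO2 as the only loss.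

## Retrosynthesis

**Lactone B (cut C3–C18, the acyl–O bond O–C21 and C18–H).** Target 23 is opened to hydroxy acid 22 and then to keto acid 21, which is cut at C3–C18 into the lactone-A core 19 and (S)-methylsuccinic anhydride 20. The usual alternative, formylation, allylation and hydrogenation, sets C20 by hydrogenation next to the labile C18–O bond. This cut takes C20 from the chiral pool, sets C18 by a catalyst and keeps the C18–O bond out of every earlier step. The forward steps must acylate the only free pyrrole α-position, open 20 at its less hindered carbonyl, reduce one face of a 2-acylpyrrole and lactonise through the acyl carbon.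

**Lactone A (cut C12–H/C13–H, then C12=C13 and O–C14, then C11–O).** Core 19 goes back to butenolide 18 by removal of H2. 18 goes back through phosphonate ester 17 to α-hydroxy ketone 15 and 2-(diethoxyphosphoryl)propanoic acid 16, and 15 goes back to ketone 14 by removal of the C11 oxygen. The all-cis hydrogens at C11, C12, C13 are the signature of syn addition of H2 anti to C10. C11, next to a carbonyl in 15 and a γ-carbon in 18, can settle trans to the C10 ethyl group. Three stereocentres thus follow from C10, whereas enolate methylation of a preformed lactone would give the C13 epimer. The forward steps need regioselective enolisation (only C11 can enolise) and facial selectivity in the hydrogenation.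

**Key disconnection (cut C9a–C1 and C3–C2, add back CO2).** Ketone 14 is unravelled through bridged adduct 13 and mesoionic dipole 12 to the lactam acid 11. This removes the pyrrole and the carbocycle at once and leaves a monocyclic caprolactam with one side chain. No stereocentre is made in the step, so it cannot fail on selectivity. Stepwise annulation of a preformed pyrrole or a Paal–Knorr closure would each need the carbocycle to be built separately. The forward reaction must generate the dipole without disturbing C9 and must add across the alkyne in the one orientation that the tether allows.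

**Ynone (cut C12–C1).** Acid 11 comes from tert-butyl ester 10, the ynone 10 from propargylic alcohol 9, and 9 from aldehyde 8 and an ethynyl Grignard reagent; 8 is the oxidation product of primary alcohol 7. A terminal ynone is chosen over a plain alkyne because it is the best dipolarophile, its carbonyl ends up as the C12 ketone needed for lactone A, and its polarity matches the dipole.

**Lactam and the C9/C10 pair (cut N4–C9a, N4–C5, C9–C8, C10–ethyl).** Hydroxy lactam 7 is the acyl-transfer isomer of amino lactone 6, which comes from chloro lactone 4 and glycine tert-butyl ester 5. The lactone carbonyl becomes the lactam carbonyl and the lactone oxygen is released as the C12 alcohol. 4 is the trans alkylation product of (S)-4-ethyl lactone 2 with 1-chloro-4-iodobutane 3, and 2 comes from 5,6-dihydro-2H-pyran-2-one 1 by asymmetric conjugate addition. A six-membered lactone is chosen because it alone gives reliable trans alkylation next to C10. Only C10 has to come from a chiral catalyst.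

## Roads not taken

**Alternative 1:** the obvious route starts from the parent pyrrole. The azepine is closed by N-alkylation and Friedel–Crafts acylation to pyrroloazepinone A1. The carbocycle is added bond by bond (C9–C10, then C1–C12), and lactone A is made in its C13-unsubstituted form A2 by a Claisen transfer and halolactonisation, followed by a final C13 methylation. Lactone B is added by formylation, Barbier addition and hydrogenation. The forward key step would be the Friedel–Crafts ring closure on the pyrrole. The chosen plan is better for three structural reasons. A1 is flat, so C9 would have to be created beside a finished pyrrole with no neighbour to direct it. Methylation of the enolate of A2 occurs on the convex face and gives the C13 epimer of the target. Each ring costs its own steps, whereas the cycloaddition closes two rings at once.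

**Alternative 2:** cut N4–C3 and N4–C9a and close the pyrrole and the azepane together by an intramolecular Paal–Knorr condensation of amino-1,4-diketone A3. The key step is simple, but A3 already contains the whole cyclohexanone with five stereocentres and lactone B. Two of its stereocentres (C9 and C18) sit α to ketones under acidic condensation conditions, and C18 is an α-acyloxy ketone prone to elimination. The difficulty is moved into the precursor, not removed, whereas 11 is a monocyclic lactam with two stereocentres.

**Alternative 3:** cut C1–C12 and close the cyclohexane by Friedel–Crafts conjugate addition of pyrrole C1 to the butenolide of A4. The cis ring fusion at C12 would be enforced by the ring and the butenolide could come from a vinylogous Mukaiyama–Michael reaction. The weakness is that C9, C10 and C11 would have to be set on an open chain attached to a finished pyrrole, with C9 again lacking a handle, and the closure needs a strong Lewis acid in the presence of an electron-rich pyrrole. In the chosen plan C9 is set by a lactone alkylation, and C11, C12 and C13 are set on a rigid ring.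

Key step: step 8

## Route

**Step 1**
Reactants: 1 5,6-dihydro-2H-pyran-2-one
Product: 2 (S)-4-ethyltetrahydro-2H-pyran-2-one
Conditions: Et2Zn, Cu(OTf)2 (2 mol%), chiral phosphoramidite ligand (4 mol%, antipode that gives the S lactone), toluene, −30 °C; aq NH4Cl
Reagents that add atoms: diethylzinc, CC[Zn]CC
Why: Copper-catalysed asymmetric conjugate addition of a dialkylzinc to a cyclic enoate, a reaction type established for unsaturated δ-lactones; the ligand fixes the face of C10, the only stereocentre of the core that must come from a catalyst.

**Step 2**
Reactants: 2 (S)-4-ethyltetrahydro-2H-pyran-2-one; 3 1-chloro-4-iodobutane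
Product: 4 (3R,4S)-3-(4-chlorobutyl)-4-ethyltetrahydro-2H-pyran-2-one
Conditions: LiN(iPr)2, THF, −78 °C; then 3, DMPU, −78 → −30 °C
Reagents that add atoms: none
Why: Alkylation of a δ-lactone enolate by the iodide end of 3; the electrophile enters anti to the adjacent C10 ethyl group, which sets C9 trans to C10.

**Step 3**
Reactants: 4 (3R,4S)-3-(4-chlorobutyl)-4-ethyltetrahydro-2H-pyran-2-one; 5 glycine tert-butyl ester
Product: 7 tert-butyl 2-{(3R)-3-[(3S)-1-hydroxypentan-3-yl]-2-oxoazepan-1-yl}acetate, via amino lactone 6 (not isolated)
Conditions: 5 (4 equiv), NaI (cat.), K2CO3, MeCN, 70 °C; remove excess 5; then 2-hydroxypyridine (20 mol%), toluene, 110 °C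
Reagents that add atoms: none
Why: Finkelstein-assisted N-alkylation gives secondary amine 6, whose nitrogen then attacks the lactone carbonyl intramolecularly (bifunctionally catalysed ester aminolysis); the six-membered lactone is exchanged for the seven-membered tertiary lactam, C12 is released as a primary alcohol, and C9 and C10 are not touched.

**Step 4**
Reactants: 7 tert-butyl 2-{(3R)-3-[(3S)-1-hydroxypentan-3-yl]-2-oxoazepan-1-yl}acetate
Product: 8 tert-butyl 2-{(3R)-2-oxo-3-[(3S)-1-oxopentan-3-yl]azepan-1-yl}acetate
Conditions: TEMPO (10 mol%), PhI(OAc)2, CH2Cl2, 25 °C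
Reagents that add atoms: none
Why: Nitroxyl-catalysed oxidation stops at the aldehyde and leaves lactam and tert-butyl ester alone; neither stereocentre is α to the new carbonyl.

**Step 5**
Reactants: 8 tert-butyl 2-{(3R)-2-oxo-3-[(3S)-1-oxopentan-3-yl]azepan-1-yl}acetate
Product: 9 tert-butyl 2-{(3R)-3-[(3S)-5-hydroxyhept-6-yn-3-yl]-2-oxoazepan-1-yl}acetate (both carbinol epimers)
Conditions: HC≡CMgBr, THF, −78 → 0 °C; aq NH4Cl
Reagents that add atoms: ethynylmagnesium bromide, C#C[Mg]Br
Why: Grignard addition to the aldehyde is much faster than attack on the tert-butyl ester or the tertiary lactam; the carbinol centre is left uncontrolled because it is oxidised in the next step.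

**Step 6**
Reactants: 9 tert-butyl 2-{(3R)-3-[(3S)-5-hydroxyhept-6-yn-3-yl]-2-oxoazepan-1-yl}acetate
Product: 10 tert-butyl 2-{(3R)-2-oxo-3-[(3S)-5-oxohept-6-yn-3-yl]azepan-1-yl}acetate
Conditions: Dess–Martin periodinane, CH2Cl2, 0 → 25 °C
Reagents that add atoms: none
Why: Mild oxidation of the propargylic alcohol gives the terminal ynone, the activated dipolarophile of the key step; neutral conditions avoid conjugate addition to it.

**Step 7**
Reactants: 10 tert-butyl 2-{(3R)-2-oxo-3-[(3S)-5-oxohept-6-yn-3-yl]azepan-1-yl}acetate
Product: 11 2-{(3R)-2-oxo-3-[(3S)-5-oxohept-6-yn-3-yl]azepan-1-yl}acetic acid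
Conditions: CF3CO2H/CH2Cl2 (1:3), 0 → 25 °C; evaporate
Reagents that add atoms: none
Why: Acidolysis of the tert-butyl ester (loss of isobutene) frees the glycine carboxyl; ynone and lactam are stable to acid.

**Step 8**
Reactants: 11 2-{(3R)-2-oxo-3-[(3S)-5-oxohept-6-yn-3-yl]azepan-1-yl}acetic acid
Product: 14 (9R,10S)-10-ethyl-12-oxo tricyclic pyrrole ketone (pyrrole N4/C3–H/C2–H/C1/C9a fused to azepane C5–C9 and to cyclohexanone C9–C12), via münchnone 12 (not isolated), via bridged cycloadduct 13 (not isolated)
Conditions: iPrN=C=NiPr (1.5 equiv), toluene (5 mM), 25 → 70 °C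
Reagents that add atoms: none
Why: Cyclodehydration of the N-acyl-N-alkylglycine unit of 11 by the carbodiimide gives the azepane-fused 1,3-oxazolium-5-olate 12, a cyclic azomethine ylide over C9a–N4–C3. Its nucleophilic C3 and iminium-like C9a add across the tethered ynone (C3 to C2, C9a to C1) to give the lactone-bridged adduct 13, which loses CO2 by cycloreversion to the aromatic pyrrole 14. The closest known reaction type is the Huisgen pyrrole synthesis from münchnones and alkynes, which is known in intramolecular form and with bicyclic münchnones from cyclic N-acyl amino acids. The pyrrole ring is closed by the (3+2) cycloaddition and retro-(4+2) loss of CO2; the cyclohexanone ring (C9a, C9, C10, C11, C12, C1) is closed in the same event in the fused mode, the three-atom tether C10–C11–C12 linking the carbon next to the dipole terminus to the near alkyne carbon so that the new C9a–C1 bond lies inside a six-membered ring. No new stereocentre survives (C9a and C3 of 13 become sp2), so the step only has to preserve C9 and C10. Regioselectivity is needed and is secured twice: the tether can reach only the C9a/C1 pairing, and the nucleophilic dipole carbon C3 is matched with the β-carbon C2 of the ynone. Selectivity over intermolecular reaction or C-acylation of the unsubstituted C3 is secured by high dilution, a non-acylating dehydrating agent and the high reactivity of a terminal ynone.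

**Step 9**
Reactants: 14 (9R,10S)-10-ethyl-12-oxo tricyclic pyrrole ketone
Product: 15 (9R,10R,11S)-10-ethyl-11-hydroxy-12-oxo tricyclic pyrrole ketone
Conditions: KN(SiMe3)2, THF, −78 °C; then 2-(phenylsulfonyl)-3-phenyloxaziridine, −78 → −40 °C; aq NH4Cl
Reagents that add atoms: 2-(phenylsulfonyl)-3-phenyloxaziridine, O=S(=O)(N1OC1c1ccccc1)c1ccccc1
Why: C11 is the only enolisable position of the vinylogous amide ketone, and enolate oxidation by an N-sulfonyloxaziridine is a standard α-hydroxylation; the oxidant should approach anti to the C10 ethyl group, and the trans α-ketol (hydroxyl and ethyl both equatorial) is also the thermodynamic epimer, so C11 follows C10.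

**Step 10**
Reactants: 15 (9R,10R,11S)-10-ethyl-11-hydroxy-12-oxo tricyclic pyrrole ketone; 16 2-(diethoxyphosphoryl)propanoic acid
Product: 18 (9R,10R,11S)-butenolide (lactone A with C12=C13, 13-methyl) fused to the tricyclic pyrrole, via phosphonate ester 17 (not isolated)
Conditions: 16, EDC·HCl, DMAP, CH2Cl2, 0 → 25 °C; then LiCl, DBU, MeCN, 25 → 60 °C
Reagents that add atoms: none
Why: Carbodiimide esterification followed by an intramolecular Horner–Wadsworth–Emmons reaction is the standard way from an α-hydroxy ketone to an α-methylbutenolide; five-membered ring closure offsets the low electrophilicity of the C12 carbonyl, and C11, now a butenolide γ-carbon, can still settle to the all-equatorial epimer under the basic conditions.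

**Step 11**
Reactants: 18 (9R,10R,11S)-butenolide
Product: 19 (9R,10R,11S,12R,13R)-lactone-A core with free C3–H
Conditions: H2 (20 bar), 10% Pd/C, EtOAc, 25 °C
Reagents that add atoms: none
Why: Heterogeneous hydrogenation adds both hydrogens to C12=C13 from the same face, the one that carries H11 and is not screened by C10 of the fused ring, as is usual for γ-substituted butenolides; this gives the cis ring fusion at C12 and puts the C13 methyl on the concave face, the all-cis hydrogen pattern of the target.

**Step 12**
Reactants: 19 (9R,10R,11S,12R,13R)-lactone-A core; 20 (S)-methylsuccinic anhydride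
Product: 21 (2S)-2-methyl-4-oxo-4-(lactone-A core-3-yl)butanoic acid
Conditions: 20, AlCl3, CH2Cl2, −20 → 0 °C; then H2O
Reagents that add atoms: none
Why: Friedel–Crafts acylation of the trialkylpyrrole at C3, its only free α-position; the anhydride opens at the less hindered CH2-bound carbonyl, as it does with arenes, so the methyl-bearing carbon becomes C20 with its configuration from the chiral pool.

**Step 13**
Reactants: 21 (2S)-2-methyl-4-oxo-4-(lactone-A core-3-yl)butanoic acid
Product: 23 target alkaloid (9R,10R,11S,12R,13R,18S,20S), via hydroxy acid 22 (not isolated)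
Conditions: RuCl[(S,S)-TsDPEN](p-cymene) (2 mol%), HCO2H/Et3N (1:2), DMF, 30 °C; then EDC·HCl, DMAP, CH2Cl2, 0 °C
Reagents that add atoms: none
Why: Asymmetric transfer hydrogenation of the heteroaryl ketone under amine-rich conditions sets C18 by catalyst control (the S,S catalyst gives the S carbinol of aryl alkyl ketones), independent of the remote core; carbodiimide lactonisation then closes lactone B through the acyl carbon, so the labile C18–O bond is never ionised and pyrrole and C20 methyl end up cis.

## Compound list

1 | 5,6-dihydro-2H-pyran-2-one | O=C1C=CCCO1 | starting material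
2 | (S)-4-ethyltetrahydro-2H-pyran-2-one | CC[C@H]1CCOC(=O)C1 | intermediate
3 | 1-chloro-4-iodobutane | ClCCCCI | starting material
4 | (3R,4S)-3-(4-chlorobutyl)-4-ethyltetrahydro-2H-pyran-2-one | CC[C@H]1CCOC(=O)[C@@H]1CCCCCl | intermediate
5 | glycine tert-butyl ester | NCC(=O)OC(C)(C)C | starting material
6 | tert-butyl N-{4-[(3R,4S)-4-ethyl-2-oxotetrahydro-2H-pyran-3-yl]butyl}glycinate (amino lactone) | CC[C@H]1CCOC(=O)[C@@H]1CCCCNCC(=O)OC(C)(C)C | intermediate
7 | tert-butyl 2-{(3R)-3-[(3S)-1-hydroxypentan-3-yl]-2-oxoazepan-1-yl}acetate | CC[C@H]([C@H]1CCCCN(CC(=O)OC(C)(C)C)C1=O)CCO | intermediate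
8 | tert-butyl 2-{(3R)-2-oxo-3-[(3S)-1-oxopentan-3-yl]azepan-1-yl}acetate | CC[C@H]([C@H]1CCCCN(CC(=O)OC(C)(C)C)C1=O)CC=O | intermediate
9 | tert-butyl 2-{(3R)-3-[(3S)-5-hydroxyhept-6-yn-3-yl]-2-oxoazepan-1-yl}acetate (carbinol centre open, both epimers) | CC[C@H]([C@H]1CCCCN(CC(=O)OC(C)(C)C)C1=O)CC(O)C#C | intermediate
10 | tert-butyl 2-{(3R)-2-oxo-3-[(3S)-5-oxohept-6-yn-3-yl]azepan-1-yl}acetate | CC[C@H]([C@H]1CCCCN(CC(=O)OC(C)(C)C)C1=O)CC(=O)C#C | intermediate
11 | 2-{(3R)-2-oxo-3-[(3S)-5-oxohept-6-yn-3-yl]azepan-1-yl}acetic acid | CC[C@H]([C@H]1CCCCN(CC(=O)O)C1=O)CC(=O)C#C | intermediate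
12 | azepane-fused 1,3-oxazol-3-ium-5-olate (münchnone) with the (3S)-5-oxohept-6-yn-3-yl chain on C9 | CC[C@H]([C@H]1CCCC[N+]2=C1OC([O-])=C2)CC(=O)C#C | intermediate
13 | lactone-bridged 3-pyrroline cycloadduct (O–C(=O) bridge from C9a to C3; bridgeheads open) | CC[C@H]1CC(=O)C2=CC3N4CCCC[C@H]1C24OC3=O | intermediate
14 | (9R,10S)-10-ethyl-12-oxo tricyclic pyrrole ketone | CC[C@H]1CC(=O)c2ccn3c2[C@@H]1CCCC3 | intermediate
15 | (9R,10R,11S)-10-ethyl-11-hydroxy-12-oxo tricyclic pyrrole ketone | CC[C@H]1[C@H](O)C(=O)c2ccn3c2[C@@H]1CCCC3 | intermediate
16 | 2-(diethoxyphosphoryl)propanoic acid (racemic) | CCOP(=O)(OCC)C(C)C(=O)O | starting material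
17 | 11-O-[2-(diethoxyphosphoryl)propanoyl] ester of 15 | CC[C@H]1[C@H](OC(=O)C(C)P(=O)(OCC)OCC)C(=O)c2ccn3c2[C@@H]1CCCC3 | intermediate
18 | (9R,10R,11S)-butenolide (C12=C13, 13-methyl) fused to the tricyclic pyrrole | CC[C@H]1[C@@H]2OC(=O)C(C)=C2c2ccn3c2[C@@H]1CCCC3 | intermediate
19 | (9R,10R,11S,12R,13R)-lactone-A core with free C3–H | CC[C@H]1[C@@H]2OC(=O)[C@H](C)[C@@H]2c2ccn3c2[C@@H]1CCCC3 | intermediate
20 | (S)-methylsuccinic anhydride [(3S)-3-methyloxolane-2,5-dione] | O=C1C[C@H](C)C(=O)O1 | starting material
21 | (2S)-2-methyl-4-oxo-4-(lactone-A core-3-yl)butanoic acid | CC[C@H]1[C@@H]2OC(=O)[C@H](C)[C@@H]2c2cc(C(=O)C[C@H](C)C(=O)O)n3c2[C@@H]1CCCC3 | intermediate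
22 | (2S,4S)-4-hydroxy-2-methyl-4-(lactone-A core-3-yl)butanoic acid | CC[C@H]1[C@@H]2OC(=O)[C@H](C)[C@@H]2c2cc([C@@H](O)C[C@H](C)C(=O)O)n3c2[C@@H]1CCCC3 | intermediate
23 | target alkaloid CNP0232452.6 (9R,10R,11S,12R,13R,18S,20S) | CC[C@H]1[C@@H]2OC(=O)[C@H](C)[C@@H]2c2cc([C@@H]3C[C@H](C)C(=O)O3)n3c2[C@@H]1CCCC3 | target

## Step count and least certain steps

Total steps: 13. Longest linear sequence: 13 (1 → 23); all other reactants are commercial.

**Step 8 (key step).** The most likely failures are loss of configuration at C9 and consumption of the dipole before cycloaddition. C9–H is α to the oxazolium carbon of 12 and can be shuttled through an exocyclic enamine tautomer. The C3-unsubstituted dipole can also acylate itself, dimerise or rearrange to an N-acylurea before it reaches the alkyne. The fallback sets out from 10 and uses a different dipole that needs no cyclodehydration and has C3 blocked. MeOTf in CH2Cl2 should O-methylate the tertiary lactam to the lactim ether triflate F1. Et3N then removes a proton from the N–CH2–CO2tBu carbon to give an ester-stabilised alkoxy azomethine ylide, which adds across the tethered ynone. Loss of methanol from the adduct should give the pyrrole tert-butyl ester F2. Acidolysis with CF3CO2H gives the pyrrole-3-carboxylic acid F3 (carboxyl on C3), which decarboxylates on warming and rejoins the route at 14. C9 stays α to an iminium carbon in F1, so base and time would be kept to the minimum.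

**Step 3.** What may go wrong is intermolecular aminolysis of the lactone by excess 5, over-alkylation of the amine, or a slow seven-membered acyl transfer by a hindered, weakly nucleophilic secondary amine. The fallback sets out from 2 and closes the azepane ring by metathesis. Alkylation of the enolate of 2 with allyl bromide gives (3R,4S)-3-allyl-4-ethyltetrahydro-2H-pyran-2-one F4. AlMe3-mediated aminolysis with tert-butyl N-allylglycinate opens it to tert-butyl N-allyl-N-[(2R,3S)-2-allyl-3-ethyl-5-hydroxypentanoyl]glycinate F5. Ring-closing metathesis with the second-generation Grubbs catalyst gives tert-butyl 2-{(3R)-3-[(3S)-1-hydroxypentan-3-yl]-2-oxo-2,3,4,7-tetrahydro-1H-azepin-1-yl}acetate F6, and hydrogenation (H2, Pd/C) of the ring alkene rejoins the route at 7.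

**Step 11.** What may go wrong is slow or unselective hydrogen uptake at the tetrasubstituted donor–acceptor alkene, with hydrogenolysis of the allylic C11–O bond or saturation of the pyrrole if the conditions are forced. The fallback sets out from 18 and reduces ionically. CF3CO2H protonates C13 of the vinylogous carbamate, and Et3SiH delivers hydride to the pyrrole-stabilised C12 cation from the convex face, which fixes the cis fusion. Any C13 epimer of 19, F7, is converged by deprotonation with LiN(iPr)2 and kinetic protonation of the lactone enolate from the convex face, which returns the concave methyl and rejoins the route at 19.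

**Step 13.** What may go wrong is slow hydride transfer to a vinylogous amide carbonyl, erosion of facial selectivity by the flanking N-alkyl group, or ionisation of the pyrrolylcarbinol with loss of configuration at C18. Uncertain regioselectivity in step 12 is bypassed by the same fallback. It sets out from 19. Vilsmeier formylation (POCl3, DMF) gives the 3-formyl core F8. A chromium-catalysed asymmetric 2-(ethoxycarbonyl)allylation with ethyl 2-(bromomethyl)acrylate (CrCl2, chiral bisoxazoline ligand, Mn powder, Me3SiCl) and lactonisation give the (18S)-α-methylene lactone F9. Hydrogenation with RhCl(PPh3)3 from the face anti to the pyrrole sets C20 cis and reaches 23 directly.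

## Further compounds

F1 | step 8 | O-methyl lactim ether triflate of 10 | CC[C@H]([C@H]1CCCC[N+](CC(=O)OC(C)(C)C)=C1OC)CC(=O)C#C.[O-]S(=O)(=O)C(F)(F)F
F2 | step 8 | tert-butyl ester of the 3-carboxy derivative of 14 | CC[C@H]1CC(=O)c2cc(C(=O)OC(C)(C)C)n3c2[C@@H]1CCCC3
F3 | step 8 | 3-carboxylic acid of 14 | CC[C@H]1CC(=O)c2cc(C(=O)O)n3c2[C@@H]1CCCC3
F4 | step 3 | (3R,4S)-3-allyl-4-ethyltetrahydro-2H-pyran-2-one | CC[C@H]1CCOC(=O)[C@@H]1CC=C
F5 | step 3 | tert-butyl N-allyl-N-[(2R,3S)-2-allyl-3-ethyl-5-hydroxypentanoyl]glycinate | CC[C@@H](CCO)[C@@H](CC=C)C(=O)N(CC=C)CC(=O)OC(C)(C)C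
F6 | step 3 | tert-butyl 2-{(3R)-3-[(3S)-1-hydroxypentan-3-yl]-2-oxo-2,3,4,7-tetrahydro-1H-azepin-1-yl}acetate | CC[C@H]([C@H]1CC=CCN(CC(=O)OC(C)(C)C)C1=O)CCO
F7 | step 11 | C13 epimer of 19 | CC[C@H]1[C@@H]2OC(=O)[C@@H](C)[C@@H]2c2ccn3c2[C@@H]1CCCC3
F8 | step 13 | 3-formyl derivative of 19 | CC[C@H]1[C@@H]2OC(=O)[C@H](C)[C@@H]2c2cc(C=O)n3c2[C@@H]1CCCC3
F9 | step 13 | (18S)-α-methylene lactone B on the core of 19 | CC[C@H]1[C@@H]2OC(=O)[C@H](C)[C@@H]2c2cc([C@@H]3CC(=C)C(=O)O3)n3c2[C@@H]1CCCC3
A1 | alternative 1 | 6,7,8,9-tetrahydro-5H-pyrrolo[1,2-a]azepin-9-one | O=C1CCCCn2cccc12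
A2 | alternative 1 | C13-unsubstituted lactone-A core (19 without the 13-methyl) | CC[C@H]1[C@@H]2OC(=O)C[C@@H]2c2ccn3c2[C@@H]1CCCC3
A3 | alternative 2 | amino-1,4-diketone (cyclohexanone with lactone A, 4-aminobutyl at C9 and the lactone-B acylmethyl at C1) | CC[C@H]1[C@@H]2OC(=O)[C@H](C)[C@@H]2C(CC(=O)[C@@H]2C[C@H](C)C(=O)O2)C(=O)[C@@H]1CCCCN
A4 | alternative 3 | pyrroloazepine with a C9 side chain ending in the α-methylbutenolide | CC[C@@H]([C@@H]1OC(=O)C(C)=C1)[C@H]1CCCCn2cccc12
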